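**Retrosynthetic overview**
- The strategy rests on the cyclopentane. Its CH bearing the C(=CH2) carbon of the eleven-membered ring is cis-vicinal to the ring-fusion CH bonded to the methyl-bearing sp2 carbon of the cyclohexene, which is an ene retron. The adjacent quaternary fusion carbon carries three oxygenated one-carbon arms (CH2OH, the five-ring CH–OAc, the six-ring CH–OH), so it can start as the symmetric C(CH2OH)2 carbon of a malonate.
- Late stage: the acetate is placed while a ketal masks the 1,3-diol. The six-ring CH–OH comes from hydroxymethyl-directed epoxidation of a cyclohexadiene followed by hydride opening at the allylic carbon. The eleven-membered ring is cut at its CH2–C(sp2) bond (intramolecular B-alkyl Suzuki coupling of a dienyl triflate).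
- The cyclohexenone is opened by a retro-aldol condensation (methyl ketone plus one of two formyl arms), and the cyclopentane by a retro type I ene reaction to an acyclic 1,6-diene with a spiro-ketal hub.
- The ene precursor comes from three pieces: an (E)-alkenyl iodide from (S)-β-citronellene, a resolved epoxide from diethyl bis(hydroxymethyl)malonate, and a keto ylide from 3-bromobutan-2-one.
- Ring order: cyclopentane, then cyclohexenone, then eleven-membered ring.

Key step: step 18

Assumption: the usual empirical sense of the hydrolytic kinetic resolution is taken to hold for 13, meaning the (S,S)-(salen)Co catalyst hydrates the (R)-enantiomer of an alkyl-substituted terminal epoxide. If it does not hold, the (R,R)-catalyst is used.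

Convention: bi- and tricyclic compounds are named with indene numbering of the hydrindane core. C1 is the five-ring CH bearing the C(=CH2) carbon, C2 is CH2, C3 is CH–O, C3a is the quaternary fusion carbon, and C4 and C5 are the next six-ring carbons. C6 is the carbon that first carries the ketone, C7 is the methyl-bearing carbon, and C7a is the fusion CH. β is the face of H-7a. Absolute configurations are those of the SMILES in the list.

Step 1
Reactants: 1 (S)-3,7-dimethylocta-1,6-diene ((S)-β-citronellene)
Product: 2 (S)-4-methylhex-5-enal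
Conditions: O3, CH2Cl2, Sudan III, −78 °C (stopped at decolourisation); Me2S, −78 °C → rt
Reagents that add atoms: ozone, [O-][O+]=O
Why: Chemoselective ozonolysis with reductive work-up, in which the electron-rich trisubstituted alkene takes up ozone much faster than the monosubstituted vinyl group and the stereocentre is not involved.

Step 2
Reactants: 2 (S)-4-methylhex-5-enal
Product: 3 (S)-4-methylhex-5-en-1-ol
Conditions: NaBH4, MeOH, 0 °C
Reagents that add atoms: none
Why: Borohydride reduction of an aldehyde, which leaves the vinyl group and the stereocentre untouched.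

Step 3
Reactants: 3 (S)-4-methylhex-5-en-1-ol
Product: 4 (S)-6-iodo-3-methylhex-1-ene
Conditions: I2, PPh3, imidazole, CH2Cl2, 0 °C → rt
Reagents that add atoms: iodine, II
Why: Appel-type iodination, in which the alkoxyphosphonium ion of the primary alcohol is displaced by iodide in an SN2 step remote from the stereocentre.

Step 4
Reactants: 4 (S)-6-iodo-3-methylhex-1-ene
Product: 5 (S)-6-methyloct-7-en-1-yne
Conditions: HC≡CLi·H2NCH2CH2NH2, DMSO, 10 °C → rt
Reagents that add atoms: lithium acetylide–ethylenediamine complex, [Li]C#C.NCCN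
Why: SN2 alkylation of an acetylide by an unhindered primary iodide in a dipolar aprotic solvent, which adds the two carbons that become the exocyclic-methylene carbon and its cyclopentane neighbour.

Step 5
Reactants: 5 (S)-6-methyloct-7-en-1-yne
Product: 7 (S,E)-1-iodo-2,6-dimethylocta-1,7-diene, via alkenyldimethylalane 6 (not isolated)
Conditions: Me3Al, Cp2ZrCl2 (cat.), CH2Cl2, 0 °C → rt; I2, THF, −30 → 0 °C
Reagents that add atoms: trimethylaluminium, C[Al](C)C; iodine, II
Why: Negishi carboalumination adds methyl and aluminium syn across the terminal alkyne (Al at the terminus) faster than it touches the branched vinyl group, and iodinolysis proceeds with retention, so the new methyl (the future =CH2) is cis to iodine.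

Step 6
Reactants: 8 diethyl 2,2-bis(hydroxymethyl)malonate
Product: 9 diethyl 2,2-dimethyl-1,3-dioxane-5,5-dicarboxylate
Conditions: Me2C(OMe)2, TsOH·H2O (cat.), acetone, rt
Reagents that add atoms: 2,2-dimethoxypropane, COC(C)(C)OC
Why: Acid-catalysed transketalisation closes a six-membered ketal on the 1,3-diol and keeps the central carbon symmetric.

Step 7
Reactants: 9 diethyl 2,2-dimethyl-1,3-dioxane-5,5-dicarboxylate
Product: 10 (2,2-dimethyl-1,3-dioxane-5,5-diyl)dimethanol
Conditions: LiAlH4, THF, 0 °C → rt; H2O/aq. NaOH work-up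
Reagents that add atoms: none
Why: LiAlH4 reduction of both esters, to which the ketal is inert, gives a pentaerythritol-type carbon with two equivalent free arms.

Step 8
Reactants: 10 (2,2-dimethyl-1,3-dioxane-5,5-diyl)dimethanol
Product: 11 {5-[(4-methoxybenzyloxy)methyl]-2,2-dimethyl-1,3-dioxan-5-yl}methanol
Conditions: NaH (1 equiv), PMBCl (1 equiv), Bu4NI (cat.), THF/DMF, 0 °C → rt
Reagents that add atoms: 4-methoxybenzyl chloride, COc1ccc(CCl)cc1
Why: Williamson mono-etherification of a symmetric diol with one equivalent of base and halide, where unreacted diol and bis-ether are easily separated and no stereocentre arises.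

Step 9
Reactants: 11 {5-[(4-methoxybenzyloxy)methyl]-2,2-dimethyl-1,3-dioxan-5-yl}methanol
Product: 12 5-[(4-methoxybenzyloxy)methyl]-2,2-dimethyl-1,3-dioxane-5-carbaldehyde
Conditions: Dess–Martin periodinane, CH2Cl2, 0 °C → rt
Reagents that add atoms: none
Why: Dess–Martin oxidation of a neopentyl primary alcohol gives an aldehyde without α-hydrogen, so it can neither enolise nor eliminate alkoxide.

Step 10
Reactants: 12 5-[(4-methoxybenzyloxy)methyl]-2,2-dimethyl-1,3-dioxane-5-carbaldehyde
Product: 13 rac-5-[(4-methoxybenzyloxy)methyl]-2,2-dimethyl-5-(oxiran-2-yl)-1,3-dioxane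
Conditions: Me3S+ I−, NaH, DMSO/THF, 0 °C → rt
Reagents that add atoms: trimethylsulfonium iodide, C[S+](C)C.[I-]
Why: Corey–Chaykovsky epoxidation, in which the small reactive sulfonium methylide adds even to a hindered non-enolisable aldehyde and the betaine closes to the racemic terminal epoxide.

Step 11
Reactants: 13 rac-5-[(4-methoxybenzyloxy)methyl]-2,2-dimethyl-5-(oxiran-2-yl)-1,3-dioxane
Product: 14 (S)-5-[(4-methoxybenzyloxy)methyl]-2,2-dimethyl-5-(oxiran-2-yl)-1,3-dioxane
Conditions: (S,S)-(salen)Co(III)OAc (cat.), H2O (0.55 equiv), THF (minimum), 0 °C → rt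
Reagents that add atoms: none
Why: Hydrolytic kinetic resolution, in which the chiral cobalt catalyst hydrates one enantiomer at its CH2 terminus much faster than the other (a discrimination known to extend to tert-alkyl-substituted terminal epoxides), so unreacted (S)-14 is separated from the polar diol and fixes the future acetoxy-bearing carbon.

Step 12
Reactants: 7 (S,E)-1-iodo-2,6-dimethylocta-1,7-diene; 14 (S)-5-[(4-methoxybenzyloxy)methyl]-2,2-dimethyl-5-(oxiran-2-yl)-1,3-dioxane
Product: 16 (1R,3E,8S)-1-{5-[(4-methoxybenzyloxy)methyl]-2,2-dimethyl-1,3-dioxan-5-yl}-4,8-dimethyldeca-3,9-dien-1-ol, via alkenyllithium 15 (not isolated)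
Conditions: 7, t-BuLi (2 equiv), Et2O, −78 °C; BF3·OEt2, then 14, −78 °C
Reagents that add atoms: none
Why: Iodine–lithium exchange with retention of alkene geometry is followed by BF3-assisted SN2 opening of the epoxide at its unhindered CH2, so the C–O stereocentre is untouched and its descriptor changes only through CIP priorities.

Step 13
Reactants: 16 (1R,3E,8S)-1-{5-[(4-methoxybenzyloxy)methyl]-2,2-dimethyl-1,3-dioxan-5-yl}-4,8-dimethyldeca-3,9-dien-1-ol
Product: 17 tert-butyldimethylsilyl ether of 16
Conditions: TBSOTf, 2,6-lutidine, CH2Cl2, 0 °C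
Reagents that add atoms: tert-butyldimethylsilyl triflate, CC(C)(C)[Si](C)(C)OS(=O)(=O)C(F)(F)F
Why: The silyl triflate is reactive enough for this carbinol next to a quaternary carbon, the hindered base shields ketal and PMB ether from acid, and the bulky ether later steers the ene reaction.

Step 14
Reactants: 17 tert-butyldimethylsilyl ether of 16
Product: 18 {5-[(1R,3E,8S)-1-(tert-butyldimethylsilyloxy)-4,8-dimethyldeca-3,9-dien-1-yl]-2,2-dimethyl-1,3-dioxan-5-yl}methanol
Conditions: DDQ, CH2Cl2/pH 7 buffer, 0 °C
Reagents that add atoms: none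
Why: Oxidative PMB cleavage (electron transfer from the electron-rich arene, then hydrolysis of the oxocarbenium ion) in a buffered two-phase medium leaves isolated alkenes, silyl ether and ketal intact.

Step 15
Reactants: 18 {5-[(1R,3E,8S)-1-(tert-butyldimethylsilyloxy)-4,8-dimethyldeca-3,9-dien-1-yl]-2,2-dimethyl-1,3-dioxan-5-yl}methanol
Product: 19 5-[(1R,3E,8S)-1-(tert-butyldimethylsilyloxy)-4,8-dimethyldeca-3,9-dien-1-yl]-2,2-dimethyl-1,3-dioxane-5-carbaldehyde
Conditions: Dess–Martin periodinane, CH2Cl2, 0 °C → rt
Reagents that add atoms: none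
Why: Dess–Martin oxidation of the neopentyl alcohol under mild non-basic conditions gives a non-enolisable aldehyde whose carbon becomes the fusion CH.

Step 16
Reactants: 20 3-bromobutan-2-one
Product: 22 3-(triphenyl-λ5-phosphanylidene)butan-2-one, via phosphonium bromide 21 (not isolated)
Conditions: PPh3, toluene, 80 °C; aq. NaOH, CH2Cl2, rt
Reagents that add atoms: triphenylphosphine, c1ccc(cc1)P(c1ccccc1)c1ccccc1
Why: SN2 quaternisation of the phosphine by the α-bromo ketone and deprotonation of the acidic α-CH give the isolable keto-stabilised ylide.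

Step 17
Reactants: 19 5-[(1R,3E,8S)-1-(tert-butyldimethylsilyloxy)-4,8-dimethyldeca-3,9-dien-1-yl]-2,2-dimethyl-1,3-dioxane-5-carbaldehyde; 22 3-(triphenyl-λ5-phosphanylidene)butan-2-one
Product: 23 (E)-4-{5-[(1R,3E,8S)-1-(tert-butyldimethylsilyloxy)-4,8-dimethyldeca-3,9-dien-1-yl]-2,2-dimethyl-1,3-dioxan-5-yl}-3-methylbut-3-en-2-one
Conditions: 22 (excess), toluene, 110 °C
Reagents that add atoms: none
Why: Wittig olefination with a stabilised ylide, run hot and with excess ylide because the aldehyde is neopentyl (it cannot enolise or epimerise), should place the quaternary carbon trans to the acetyl group (E).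

Step 18
Reactants: 23 (E)-4-{5-[(1R,3E,8S)-1-(tert-butyldimethylsilyloxy)-4,8-dimethyldeca-3,9-dien-1-yl]-2,2-dimethyl-1,3-dioxan-5-yl}-3-methylbut-3-en-2-one
Product: 24 3-{4-(tert-butyldimethylsilyloxy)-8,8-dimethyl-2-[(S)-6-methylocta-1,7-dien-2-yl]-7,9-dioxaspiro[4.5]decan-1-yl}butan-2-one; the C1 and C2 side chains are cis to each other and trans to the C4 silyloxy group, and the CH(CH3) next to the ketone is undefined
Conditions: degassed toluene (ca. 0.01 M), BHT (cat.), silylated sealed tube, 200 °C
Reagents that add atoms: none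
Why: This is a concerted, suprafacial thermal Alder-ene reaction in which the trisubstituted alkene is the ene and the enone the enophile: the alkene CH bonds to the enone β-carbon, a hydrogen of the vinylic methyl passes to the α-carbon, and the π-bond moves out to the 1,1-disubstituted methylene. The closest known reaction type is the thermal cyclisation of 1,6-dienes carrying an enoate or enone enophile, as used for cis-3,4-disubstituted kainoid pyrrolidines. The cyclopentane closes in the type I mode (both new substituents exocyclic to the new ring) through a transition state in which the forming five-membered ring is cis-fused to the six-centre ene array. The two new ring methines are cis because C–C bonding and H transfer occur on one face of each π-system and the three-atom tether cannot span the trans-fused alternative; their absolute sense should follow from the silyloxy carbon, whose bulky OTBS group stays on the ring face away from the stacked ene/enophile array, so both side chains end trans to it (the methine next to the ketone is erased in step 24). The step needs hydrogen abstraction from methyl rather than from the chain methylene, which is favoured because the E-alkene holds the methyl cis to the tether where the uncrowded tether-exo transition state can use it, and because primary hydrogens transfer more readily. It also needs ene closure over hetero-Diels–Alder addition or polymerisation, which is helped by the short tether, the gem-disubstitution of the spiro-dioxane, the absence of γ-hydrogens, dilution and BHT.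

Step 19
Reactants: 24 ene product (spiro ketal methyl ketone)
Product: 25 3-{3-(tert-butyldimethylsilyloxy)-2,2-bis(hydroxymethyl)-5-[(S)-6-methylocta-1,7-dien-2-yl]cyclopentyl}butan-2-one (ring stereochemistry as in 24)
Conditions: AcOH/THF/H2O, 40 °C
Reagents that add atoms: none
Why: Mild aqueous acid hydrolysis of the 1,3-dioxane ketal spares the hindered secondary TBS ether, and the water-rich medium keeps the keto diol from closing to internal ketals.

Step 20
Reactants: 25 keto diol
Product: 26 2-(tert-butyldimethylsilyloxy)-4-[(S)-6-methylocta-1,7-dien-2-yl]-5-(3-oxobutan-2-yl)cyclopentane-1,1-dicarbaldehyde (ring stereochemistry as in 24)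
Conditions: Dess–Martin periodinane (excess), CH2Cl2, rt
Reagents that add atoms: none
Why: Double Dess–Martin oxidation under non-basic conditions (any hemiketal with the ketone reopens at rt) gives a non-enolisable 1,3-dialdehyde that is used without delay.

Step 21
Reactants: 26 keto dialdehyde
Product: 28 3β-(tert-butyldimethylsilyloxy)-3aβ-formyl-7-methyl-1α-[(S)-6-methylocta-1,7-dien-2-yl]-1,2,3,3a,7,7a-hexahydro-6H-inden-6-one (cis-fused; C4=C5; C7 undefined), via aldol adduct 27 (not isolated)
Conditions: Bn2NH2+ CF3CO2− (cat.), benzene, 50 °C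
Reagents that add atoms: none
Why: In this amine-salt-catalysed intramolecular aldol condensation (6-enolexo) only the methyl terminus of the ketone can reach a formyl group through a six-membered ring; closure onto the formyl group on the side-chain face gives the less strained cis-hydrindenone while the other formyl group is shielded by the adjacent OTBS group, which fixes the quaternary centre, and the near-neutral medium limits deformylation.

Step 22
Reactants: 28 formyl enone
Product: 29 3β-(tert-butyldimethylsilyloxy)-3aβ-(hydroxymethyl)-7-methyl-1α-[(S)-6-methylocta-1,7-dien-2-yl]-1,2,3,3a,7,7a-hexahydro-6H-inden-6-one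
Conditions: NaBH4, CH2Cl2/MeOH, −78 °C
Reagents that add atoms: none
Why: In this chemoselective low-temperature borohydride reduction the aldehyde is reduced much faster than the conjugated ketone, and prompt reduction removes the deformylation-prone γ-formyl enone.

Step 23
Reactants: 29 hydroxymethyl enone
Product: 30 triethylsilyl ether of 29
Conditions: TESCl, imidazole, CH2Cl2, 0 °C
Reagents that add atoms: chlorotriethylsilane, CC[Si](Cl)(CC)CC
Why: Silylation of the primary alcohol prevents vinylogous retro-aldol loss of formaldehyde under the strong base of the next step, and TES can later be removed in the presence of TBS.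

Step 24
Reactants: 30 triethylsilyl ether of 29
Product: 32 3β-(tert-butyldimethylsilyloxy)-7-methyl-1α-[(S)-6-methylocta-1,7-dien-2-yl]-3aβ-(triethylsilyloxymethyl)-2,3,3a,7a-tetrahydro-1H-inden-6-yl trifluoromethanesulfonate (C4=C5 plus C6=C7), via lithium dienolate 31 (not isolated)
Conditions: LDA, THF, −78 °C; PhNTf2, −78 → 0 °C
Reagents that add atoms: N-phenylbis(trifluoromethanesulfonimide), O=S(=O)(N(c1ccccc1)S(=O)(=O)C(F)(F)F)C(F)(F)F
Why: Kinetic α′-deprotonation is the only option because the γ-carbon is quaternary, and O-sulfonylation of the cross-conjugated dienolate gives the dienyl triflate, turning the undefined C7 methine into the tetrasubstituted alkene carbon.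

Step 25
Reactants: 32 dienyl triflate
Product: 34 tricyclic triene with the 5-6-11 skeleton of the target (3β-OTBS; 3aβ-CH2OTES; C4=C5 plus C6=C7; exocyclic methylene), via trialkylborane 33 (not isolated)
Conditions: Sia2BH (from BH3·THF, 2-methylbut-2-ene), THF, 0 °C; slow addition to PdCl2(dppf) (cat.), AsPh3 (cat.), Cs2CO3, DMF/THF/H2O, 50 °C, ca. 1 mM
Reagents that add atoms: none
Why: Disiamylborane hydroborates the monosubstituted vinyl group in preference to the hindered 1,1-disubstituted methylene (a distinction 9-BBN does not make), and the primary B-alkyl group then undergoes intramolecular B-alkyl Suzuki–Miyaura coupling with the enol triflate under high dilution to close the eleven-membered ring, which contains the alkene as an E unit and leaves every stereocentre unchanged.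

Step 26
Reactants: 34 tricyclic triene (TES ether)
Product: 35 tricyclic triene with free 3aβ-hydroxymethyl group
Conditions: PPTS (cat.), MeOH/CH2Cl2, 0 °C → rt
Reagents that add atoms: none
Why: Mild acid-catalysed methanolysis removes the primary TES ether far faster than the hindered secondary TBS ether and is too weak to protonate the diene.

Step 27
Reactants: 35 tricyclic triene with free 3aβ-hydroxymethyl group
Product: 36 4β,5β-epoxide of 35 (vinyl epoxide; C6=C7 and the exocyclic methylene intact)
Conditions: VO(acac)2 (cat.), t-BuOOH (decane), toluene, 0 °C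
Reagents that add atoms: tert-butyl hydroperoxide, CC(C)(C)OO
Why: In this vanadium-catalysed hydroxyl-directed epoxidation the alkoxide-bound peroxide reaches only the homoallylic C4=C5 bond and delivers oxygen on the β face of the hydroxymethyl group, which sets C4 and overrides the intrinsic preference of peracids for the tetrasubstituted alkene.

Step 28
Reactants: 36 vinyl epoxide
Product: 37 4β-hydroxy-3aβ-(hydroxymethyl) tricycle with 3β-OTBS (C6=C7 kept; C5 now CH2)
Conditions: LiEt3BH (excess), THF, 0 °C → rt
Reagents that add atoms: none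
Why: Hydride opens the epoxide by SN2 attack at the allylic C5, which is both activated and the only accessible site because C4 is neopentyl and the SN2′ terminus C7 is fully substituted, so the C4–O bond and its configuration are kept; a π-allylpalladium/formate reduction is avoided because it tends to deliver hydride to the more substituted allyl terminus and would shift the alkene.

Step 29
Reactants: 37 1,3-diol
Product: 38 acetonide of 37 (1,3-dioxane across 3a-CH2O and 4β-O, cis-fused to the six-membered ring)
Conditions: Me2C(OMe)2, PPTS (cat.), CH2Cl2, rt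
Reagents that add atoms: 2,2-dimethoxypropane, COC(C)(C)OC
Why: Acid-catalysed ketalisation of the cis-disposed 1,3-diol masks both free hydroxyl groups in one operation, so that only the C3 oxygen can be acetylated later.

Step 30
Reactants: 38 acetonide of 37
Product: 39 3β-alcohol (TBS removed, acetonide kept)
Conditions: TBAF, THF, rt → 50 °C
Reagents that add atoms: none
Why: Fluoride-induced desilylation is driven by Si–F bond formation and leaves ketal and alkenes untouched, with warming allowed for the hindered position.

Step 31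
Reactants: 39 3β-alcohol
Product: 40 3β-acetate (acetonide kept)
Conditions: Ac2O, Et3N, DMAP (cat.), CH2Cl2, rt
Reagents that add atoms: acetic anhydride, CC(=O)OC(C)=O
Why: DMAP-catalysed acylation through the acylpyridinium ion esterifies the hindered secondary alcohol with retention, as the C–O bond is not broken.

Step 32
Reactants: 40 3β-acetate
Product: 41 CNP0228496.1 (target)
Conditions: AcOH/H2O, rt → 40 °C
Reagents that add atoms: none
Why: Mild aqueous acid hydrolysis of the ketal frees the 1,3-diol without cleaving the acetate, and avoiding base suppresses migration of the acetyl group to the neighbouring primary hydroxyl.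

**Compound list**
1 | (S)-3,7-dimethylocta-1,6-diene | CC(C)=CCC[C@H](C)C=C | starting material
2 | (S)-4-methylhex-5-enal | O=CCC[C@H](C)C=C | intermediate
3 | (S)-4-methylhex-5-en-1-ol | OCCC[C@H](C)C=C | intermediate
4 | (S)-6-iodo-3-methylhex-1-ene | ICCC[C@H](C)C=C | intermediate
5 | (S)-6-methyloct-7-en-1-yne | C#CCCC[C@H](C)C=C | intermediate
6 | (S,E)-(2,6-dimethylocta-1,7-dien-1-yl)dimethylalane | C[Al](C)/C=C(C)/CCC[C@H](C)C=C | intermediate
7 | (S,E)-1-iodo-2,6-dimethylocta-1,7-diene | I/C=C(C)/CCC[C@H](C)C=C | intermediate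
8 | diethyl 2,2-bis(hydroxymethyl)malonate | CCOC(=O)C(CO)(CO)C(=O)OCC | starting material
9 | diethyl 2,2-dimethyl-1,3-dioxane-5,5-dicarboxylate | CCOC(=O)C1(COC(C)(C)OC1)C(=O)OCC | intermediate
10 | (2,2-dimethyl-1,3-dioxane-5,5-diyl)dimethanol | OCC1(CO)COC(C)(C)OC1 | intermediate
11 | {5-[(4-methoxybenzyloxy)methyl]-2,2-dimethyl-1,3-dioxan-5-yl}methanol | COc1ccc(COCC2(CO)COC(C)(C)OC2)cc1 | intermediate
12 | 5-[(4-methoxybenzyloxy)methyl]-2,2-dimethyl-1,3-dioxane-5-carbaldehyde | COc1ccc(COCC2(C=O)COC(C)(C)OC2)cc1 | intermediate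
13 | rac-5-[(4-methoxybenzyloxy)methyl]-2,2-dimethyl-5-(oxiran-2-yl)-1,3-dioxane | COc1ccc(COCC2(COC(C)(C)OC2)C3CO3)cc1 | intermediate
14 | (S)-5-[(4-methoxybenzyloxy)methyl]-2,2-dimethyl-5-(oxiran-2-yl)-1,3-dioxane | COc1ccc(COCC2(COC(C)(C)OC2)[C@H]3CO3)cc1 | intermediate
15 | (S,E)-(2,6-dimethylocta-1,7-dien-1-yl)lithium | [Li]/C=C(C)/CCC[C@H](C)C=C | intermediate
16 | homoallylic alcohol, (1R,3E,8S) | COc1ccc(COCC2(COC(C)(C)OC2)[C@H](O)C/C=C(\C)CCC[C@H](C)C=C)cc1 | intermediate
17 | TBS ether of 16 | COc1ccc(COCC2(COC(C)(C)OC2)[C@H](O[Si](C)(C)C(C)(C)C)C/C=C(\C)CCC[C@H](C)C=C)cc1 | intermediate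
18 | primary alcohol (PMB removed) | OCC1(COC(C)(C)OC1)[C@H](O[Si](C)(C)C(C)(C)C)C/C=C(\C)CCC[C@H](C)C=C | intermediate
19 | hub aldehyde | O=CC1(COC(C)(C)OC1)[C@H](O[Si](C)(C)C(C)(C)C)C/C=C(\C)CCC[C@H](C)C=C | intermediate
20 | 3-bromobutan-2-one | CC(Br)C(C)=O | starting material
21 | (3-oxobutan-2-yl)triphenylphosphonium bromide | CC(=O)C(C)[P+](c1ccccc1)(c1ccccc1)c1ccccc1.[Br-] | intermediate
22 | 3-(triphenyl-λ5-phosphanylidene)butan-2-one | CC(=O)C(C)=P(c1ccccc1)(c1ccccc1)c1ccccc1 | intermediate
23 | ene precursor (E-enone, E-trisubstituted alkene) | CC(=O)/C(C)=C/C1(COC(C)(C)OC1)[C@H](O[Si](C)(C)C(C)(C)C)C/C=C(\C)CCC[C@H](C)C=C | intermediate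
24 | ene product (cis-1,2-disubstituted cyclopentane, spiro ketal) | CC(=O)C(C)[C@@H]1[C@H](C(=C)CCC[C@H](C)C=C)C[C@@H](O[Si](C)(C)C(C)(C)C)C12COC(C)(C)OC2 | intermediate
25 | keto diol | CC(=O)C(C)[C@@H]1[C@H](C(=C)CCC[C@H](C)C=C)C[C@@H](O[Si](C)(C)C(C)(C)C)C1(CO)CO | intermediate
26 | keto dialdehyde | CC(=O)C(C)[C@@H]1[C@H](C(=C)CCC[C@H](C)C=C)C[C@@H](O[Si](C)(C)C(C)(C)C)C1(C=O)C=O | intermediate
27 | aldol adduct (β-hydroxy ketone) | C=C(CCC[C@H](C)C=C)[C@@H]1C[C@@H](O[Si](C)(C)C(C)(C)C)[C@]2(C=O)C(O)CC(=O)C(C)[C@H]12 | intermediate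
28 | cis-fused 3a-formyl enone | C=C(CCC[C@H](C)C=C)[C@@H]1C[C@@H](O[Si](C)(C)C(C)(C)C)[C@]2(C=O)C=CC(=O)C(C)[C@H]12 | intermediate
29 | cis-fused 3a-hydroxymethyl enone | C=C(CCC[C@H](C)C=C)[C@@H]1C[C@@H](O[Si](C)(C)C(C)(C)C)[C@]2(CO)C=CC(=O)C(C)[C@H]12 | intermediate
30 | TES ether of 29 | C=C(CCC[C@H](C)C=C)[C@@H]1C[C@@H](O[Si](C)(C)C(C)(C)C)[C@]2(CO[Si](CC)(CC)CC)C=CC(=O)C(C)[C@H]12 | intermediate
31 | lithium cross-conjugated dienolate | C=C(CCC[C@H](C)C=C)[C@@H]1C[C@@H](O[Si](C)(C)C(C)(C)C)[C@]2(CO[Si](CC)(CC)CC)C=CC(O[Li])=C(C)[C@H]12 | intermediate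
32 | dienyl triflate | C=C(CCC[C@H](C)C=C)[C@@H]1C[C@@H](O[Si](C)(C)C(C)(C)C)[C@]2(CO[Si](CC)(CC)CC)C=CC(OS(=O)(=O)C(F)(F)F)=C(C)[C@H]12 | intermediate
33 | primary alkyl(disiamyl)borane | C=C(CCC[C@H](C)CCB(C(C)C(C)C)C(C)C(C)C)[C@@H]1C[C@@H](O[Si](C)(C)C(C)(C)C)[C@]2(CO[Si](CC)(CC)CC)C=CC(OS(=O)(=O)C(F)(F)F)=C(C)[C@H]12 | intermediate
34 | tricyclic triene, TES and TBS ethers | C=C1CCC[C@H](C)CCC2=C(C)[C@@H]3[C@H]1C[C@@H](O[Si](C)(C)C(C)(C)C)[C@]3(CO[Si](CC)(CC)CC)C=C2 | intermediate
35 | tricyclic triene, free hydroxymethyl | C=C1CCC[C@H](C)CCC2=C(C)[C@@H]3[C@H]1C[C@@H](O[Si](C)(C)C(C)(C)C)[C@]3(CO)C=C2 | intermediate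
36 | 4β,5β-vinyl epoxide | C=C1CCC[C@H](C)CCC2=C(C)[C@@H]3[C@H]1C[C@@H](O[Si](C)(C)C(C)(C)C)[C@]3(CO)[C@H]4O[C@H]42 | intermediate
37 | 1,3-diol with 3β-OTBS | C=C1CCC[C@H](C)CCC2=C(C)[C@@H]3[C@H]1C[C@@H](O[Si](C)(C)C(C)(C)C)[C@]3(CO)[C@@H](O)C2 | intermediate
38 | acetonide of 37 | C=C1CCC[C@H](C)CCC2=C(C)[C@@H]3[C@H]1C[C@@H](O[Si](C)(C)C(C)(C)C)[C@@]34COC(C)(C)O[C@H]4C2 | intermediate
39 | 3β-alcohol acetonide | C=C1CCC[C@H](C)CCC2=C(C)[C@@H]3[C@H]1C[C@@H](O)[C@@]34COC(C)(C)O[C@H]4C2 | intermediate
40 | 3β-acetate acetonide | C=C1CCC[C@H](C)CCC2=C(C)[C@@H]3[C@H]1C[C@@H](OC(C)=O)[C@@]34COC(C)(C)O[C@H]4C2 | intermediate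
41 | CNP0228496.1 | C=C1CCC[C@H](C)CCC2=C(C)[C@@H]3[C@H]1C[C@@H](OC(C)=O)[C@]3(CO)[C@@H](O)C2 | target

**Step count**
- Total step count: 32.
- Longest linear sequence: 26 steps (from 8: steps 6–15 and 17–32).

**Steps most likely to fail**

Step 18 (ene cyclisation). The enophile is trisubstituted and its β-carbon is neopentyl. Ring closure may therefore be too slow at temperatures the substrate tolerates, and the silyloxy group may discriminate poorly between the two ring faces at such high temperature.
- The fallback sets out from aldehyde 19 and comes back at TES ether 30. It runs the ene reaction on a less hindered 1,2-disubstituted enophile, as in the kainoid cases, and introduces the methyl group afterwards.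
- Wittig reaction of 19 with commercial 1-(triphenylphosphoranylidene)propan-2-one gives the (E)-des-methyl enone F1. Heating F1 in toluene gives the des-methyl ene product F2.
- Aqueous acetic acid then gives the des-methyl keto diol F3, and Dess–Martin oxidation the des-methyl keto dialdehyde F4.
- Dibenzylammonium trifluoroacetate gives the des-methyl formyl enone F5, NaBH4 at −78 °C the des-methyl hydroxymethyl enone F6, and TESCl/imidazole the des-methyl TES ether F7.
- Kinetic α′-deprotonation of F7 with LDA and alkylation with MeI gives 30. The configuration of the new methine is irrelevant.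

Step 25 (macrocyclisation). Transmetallation from the hindered disiamylborane may be slow, and the eleven-membered transition state is strained. Oligomerisation, protodeboronation or hydrolysis of the triflate could then win.
- The fallback sets out from triflate 32 and comes back at triene 34. It closes the ring by carbonyl addition instead of reductive elimination.
- Borane 33, made as in step 25, is oxidised with NaBO3·4H2O to the primary alcohol triflate F8. Dess–Martin oxidation gives the aldehyde triflate F9.
- Intramolecular Nozaki–Hiyama–Kishi reaction (CrCl2, NiCl2 cat., DMF, high dilution) gives the macrocyclic dienyl carbinol F10, whose carbinol configuration is irrelevant.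
- Ac2O/DMAP gives the macrocyclic allylic acetate F11. Pd(PPh3)4/LiBHEt3 then delivers hydride to the least hindered allyl terminus and gives 34.

Step 27 (directed epoxidation). The tetrasubstituted or exocyclic alkene may be oxidised in competition, or the diene monoepoxide may open under Lewis acid catalysis.
- The fallback sets out from alcohol 35 and comes back at diol 37, bypassing 36, by a tethered hydrosilylation.
- (HMe2Si)2NH gives the dimethylsilyl ether F12. Karstedt's platinum catalyst induces intramolecular hydrosilylation of the homoallylic C4=C5 bond to the five-membered oxasilolane F13, with silicon on C4 on the β face.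
- Tamao–Fleming oxidation (H2O2, KF, KHCO3, THF/MeOH) replaces silicon by hydroxyl with retention and gives 37.

**Further compounds**
F1 | step 18 | (E)-des-methyl enone | CC(=O)/C=C/C1(COC(C)(C)OC1)[C@H](O[Si](C)(C)C(C)(C)C)C/C=C(\C)CCC[C@H](C)C=C
F2 | step 18 | des-methyl ene product | CC(=O)C[C@@H]1[C@H](C(=C)CCC[C@H](C)C=C)C[C@@H](O[Si](C)(C)C(C)(C)C)C12COC(C)(C)OC2
F3 | step 18 | des-methyl keto diol | CC(=O)C[C@@H]1[C@H](C(=C)CCC[C@H](C)C=C)C[C@@H](O[Si](C)(C)C(C)(C)C)C1(CO)CO
F4 | step 18 | des-methyl keto dialdehyde | CC(=O)C[C@@H]1[C@H](C(=C)CCC[C@H](C)C=C)C[C@@H](O[Si](C)(C)C(C)(C)C)C1(C=O)C=O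
F5 | step 18 | des-methyl formyl enone | C=C(CCC[C@H](C)C=C)[C@@H]1C[C@@H](O[Si](C)(C)C(C)(C)C)[C@]2(C=O)C=CC(=O)C[C@H]12
F6 | step 18 | des-methyl hydroxymethyl enone | C=C(CCC[C@H](C)C=C)[C@@H]1C[C@@H](O[Si](C)(C)C(C)(C)C)[C@]2(CO)C=CC(=O)C[C@H]12
F7 | step 18 | des-methyl TES ether | C=C(CCC[C@H](C)C=C)[C@@H]1C[C@@H](O[Si](C)(C)C(C)(C)C)[C@]2(CO[Si](CC)(CC)CC)C=CC(=O)C[C@H]12
F8 | step 25 | primary alcohol triflate | C=C(CCC[C@H](C)CCO)[C@@H]1C[C@@H](O[Si](C)(C)C(C)(C)C)[C@]2(CO[Si](CC)(CC)CC)C=CC(OS(=O)(=O)C(F)(F)F)=C(C)[C@H]12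
F9 | step 25 | aldehyde triflate | C=C(CCC[C@H](C)CC=O)[C@@H]1C[C@@H](O[Si](C)(C)C(C)(C)C)[C@]2(CO[Si](CC)(CC)CC)C=CC(OS(=O)(=O)C(F)(F)F)=C(C)[C@H]12
F10 | step 25 | macrocyclic dienyl carbinol | C=C1CCC[C@H](C)CC(O)C2=C(C)[C@@H]3[C@H]1C[C@@H](O[Si](C)(C)C(C)(C)C)[C@]3(CO[Si](CC)(CC)CC)C=C2
F11 | step 25 | macrocyclic allylic acetate | C=C1CCC[C@H](C)CC(OC(C)=O)C2=C(C)[C@@H]3[C@H]1C[C@@H](O[Si](C)(C)C(C)(C)C)[C@]3(CO[Si](CC)(CC)CC)C=C2
F12 | step 27 | dimethylsilyl ether | C=C1CCC[C@H](C)CCC2=C(C)[C@@H]3[C@H]1C[C@@H](O[Si](C)(C)C(C)(C)C)[C@]3(CO[SiH](C)C)C=C2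
F13 | step 27 | oxasilolane | C=C1CCC[C@H](C)CCC2=C(C)[C@@H]3[C@H]1C[C@@H](O[Si](C)(C)C(C)(C)C)[C@@]34CO[Si](C)(C)[C@H]4C2
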